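**Retrosynthetic overview**

1. The methylene bridge is made last. C8 of 5,7-dihydroxy-6-(2-methylpropanoyl)-2,2-dimethyl-2H-chromene and C3 of 6-ethyl-4-hydroxy-5-methyl-2H-pyran-2-one are joined by aminomethylation, amine loss and conjugate addition.
2. The strategy rests on the chromene C3=C4 double bond, the only non-aromatic alkene of the bicycle. It lies between quaternary C2 (two methyls, bonded to O1) and aromatic C4a, so cutting it leaves an aryl vinyl group and an O-(2-methylbut-3-en-2-yl) ether, which ring-closing metathesis rejoins.
3. The vinyl group is attached (iodination, Suzuki coupling) before the tertiary allyl ether exists, because an ortho-iodoaryl allyl ether would cyclise by carbopalladation or ionise under zerovalent palladium. A temporary silyl ether marks the hydroxyl para to the ketone, which becomes O1.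
4. Ring order: the benzene ring is bought as phloroglucinol, the pyran ring of the chromene is closed by metathesis, and the pyranone ring is made in a two-step branch (dianion acylation, lactonisation) before the final union.

Key step: step 9

Assumption: the target has no stereocentre and is drawn as the 4-hydroxy-2H-pyran-2-one tautomer; the pyranone half is not taken as purchasable and is made in two steps.

**Route**

Step 1
Reactants: 1 phloroglucinol; 2 2-methylpropanoyl chloride
Product: 3 2-methyl-1-(2,4,6-trihydroxyphenyl)propan-1-one
Conditions: AlCl3 (4 equiv), PhNO2, 65 °C; then ice, aq HCl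
Reagents that add atoms: none
Why: Friedel–Crafts C-acylation of the strongly activated ring should stop at the mono-ketone because the aluminium-chelated acyl group deactivates the ring toward a second acylation.

Step 2
Reactants: 3 2-methyl-1-(2,4,6-trihydroxyphenyl)propan-1-one
Product: 4 1-{2,6-dihydroxy-4-[tri(propan-2-yl)silyloxy]phenyl}-2-methylpropan-1-one
Conditions: TIPSCl (1.05 equiv), imidazole, DMF, 0 °C
Reagents that add atoms: chlorotri(propan-2-yl)silane, CC(C)[Si](Cl)(C(C)C)C(C)C
Why: Selective phenol silylation should occur at the 4-hydroxyl, the only one not hydrogen-bonded to the ketone and the most acidic, so the bulky silyl chloride leaves the two chelated hydroxyls alone.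

Step 3
Reactants: 4 1-{2,6-dihydroxy-4-[tri(propan-2-yl)silyloxy]phenyl}-2-methylpropan-1-one
Product: 5 1-{2,6-dihydroxy-3-iodo-4-[tri(propan-2-yl)silyloxy]phenyl}-2-methylpropan-1-one
Conditions: NIS (1.0 equiv, slow addition), DMF, 0 °C, dark
Reagents that add atoms: N-iodosuccinimide, O=C1CCC(=O)N1I
Why: Electrophilic aromatic iodination of a phenol; the two free ring carbons are equivalent and each is ortho or para to three oxygen substituents, so one equivalent of the iodinating agent should give a single mono-iodide.

Step 4
Reactants: 5 1-{2,6-dihydroxy-3-iodo-4-[tri(propan-2-yl)silyloxy]phenyl}-2-methylpropan-1-one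
Product: 6 1-{3-iodo-2,6-bis(methoxymethoxy)-4-[tri(propan-2-yl)silyloxy]phenyl}-2-methylpropan-1-one
Conditions: NaH (2.3 equiv), MOMCl (2.6 equiv), DMF, 0 °C to room temperature
Reagents that add atoms: chloromethyl methyl ether, COCCl
Why: Williamson-type O-alkylation of the two sodium phenoxides gives the bis(methoxymethyl) acetal; the strong base is needed to break the hydrogen-bond chelates to the ketone, and the hindered silyl ether should survive.

Step 5
Reactants: 6 1-{3-iodo-2,6-bis(methoxymethoxy)-4-[tri(propan-2-yl)silyloxy]phenyl}-2-methylpropan-1-one; 7 2-ethenyl-4,4,5,5-tetramethyl-1,3,2-dioxaborolane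
Product: 8 1-{3-ethenyl-2,6-bis(methoxymethoxy)-4-[tri(propan-2-yl)silyloxy]phenyl}-2-methylpropan-1-one
Conditions: 7 (1.5 equiv), Pd(OAc)2 (5 mol%), SPhos (10 mol%), K3PO4, toluene/H2O, 80 °C
Reagents that add atoms: none
Why: Suzuki–Miyaura coupling with a biarylphosphine ligand suited to a di-ortho-substituted, electron-rich aryl iodide; no allyl ether is present at this stage, so neither intramolecular Heck cyclisation nor allyl ionisation by zerovalent palladium can compete.

Step 6
Reactants: 8 1-{3-ethenyl-2,6-bis(methoxymethoxy)-4-[tri(propan-2-yl)silyloxy]phenyl}-2-methylpropan-1-one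
Product: 9 1-[3-ethenyl-4-hydroxy-2,6-bis(methoxymethoxy)phenyl]-2-methylpropan-1-one
Conditions: Bu4NF (1.1 equiv), THF, 0 °C; then AcOH (1.1 equiv)
Reagents that add atoms: none
Why: Fluoride-induced cleavage of the aryl silyl ether frees only the hydroxyl para to the ketone; the acetals and the styrene are inert to fluoride, and the mild acetic acid quench avoids acid-promoted reactions of the ortho-vinylphenol.

Step 7
Reactants: 10 2-methylbut-3-en-2-ol
Product: 11 tert-butyl 2-methylbut-3-en-2-yl carbonate
Conditions: n-BuLi, THF, 0 °C; then Boc2O, 0 °C to room temperature; aqueous work-up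
Reagents that add atoms: di-tert-butyl dicarbonate, CC(C)(C)OC(=O)OC(=O)OC(C)(C)C
Why: Acylation of the lithium tertiary alkoxide by the dicarbonate gives the mixed allylic carbonate, a standard leaving group for palladium allyl chemistry.

Step 8
Reactants: 9 1-[3-ethenyl-4-hydroxy-2,6-bis(methoxymethoxy)phenyl]-2-methylpropan-1-one; 11 tert-butyl 2-methylbut-3-en-2-yl carbonate
Product: 12 1-[3-ethenyl-2,6-bis(methoxymethoxy)-4-(2-methylbut-3-en-2-yloxy)phenyl]-2-methylpropan-1-one
Conditions: 11 (1.5 equiv), Pd(PPh3)4 (5 mol%), THF, 0 °C, dark
Reagents that add atoms: none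
Why: Tsuji–Trost O-allylation: zerovalent palladium ionises the carbonate, loss of CO2 gives tert-butoxide that deprotonates the single free phenol, and the phenoxide attacks the more substituted terminus of the 1,1-dimethylallyl palladium cation, which at 0 °C should give the branched tertiary ether as the kinetic product.

Step 9
Reactants: 12 1-[3-ethenyl-2,6-bis(methoxymethoxy)-4-(2-methylbut-3-en-2-yloxy)phenyl]-2-methylpropan-1-one
Product: 13 1-[5,7-bis(methoxymethoxy)-2,2-dimethyl-2H-chromen-6-yl]-2-methylpropan-1-one
Conditions: second-generation Grubbs catalyst (H2IMes)(PCy3)Cl2Ru=CHPh (5 mol%), CH2Cl2 (0.005 M), 25–35 °C, argon sparge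
Reagents that add atoms: none
Why: Olefin metathesis by the Chauvin mechanism: the ruthenium benzylidene exchanges onto the more accessible aryl vinyl group, the new alkylidene adds across the neighbouring 1,1-dimethylallyl alkene to give a ruthenacyclobutane, and cycloreversion releases the chromene and Ru=CH2, which re-enters the cycle while ethene leaves the solution. The closest known reaction type is the ring-closing metathesis of 2-vinylaryl allyl ethers to 2H-chromenes. The pyran ring closes as a six-membered ring by forming the C3=C4 bond between two terminal alkenes held ortho on the arene, so the new alkene can only be cis and no stereocentre is created. The selectivity needed is ring closure over intermolecular cross-metathesis, over ruthenium-hydride alkene migration and over [3,3] shift of the tertiary allyl ether to the free C8 carbon. The ortho placement of the two alkenes, the Thorpe–Ingold effect of the geminal methyls, the reluctance of the hindered 1,1-dimethylallyl alkene to homodimerise, high dilution and a temperature at or below 35 °C should secure it.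

Step 10
Reactants: 13 1-[5,7-bis(methoxymethoxy)-2,2-dimethyl-2H-chromen-6-yl]-2-methylpropan-1-one
Product: 14 1-(5,7-dihydroxy-2,2-dimethyl-2H-chromen-6-yl)-2-methylpropan-1-one
Conditions: 3 M aq HCl, MeOH, 40 °C
Reagents that add atoms: none
Why: Acid-catalysed acetal cleavage (transfer of the methoxymethyl groups to methanol) is fast for aryl acetals ortho to a carbonyl, and the 2,2-dimethylchromene alkene should tolerate dilute acid at this temperature.

Step 11
Reactants: 15 methyl 3-oxopentanoate; 16 N-methoxy-N-methylpropanamide
Product: 17 methyl 4-methyl-3,5-dioxoheptanoate (racemic at C4)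
Conditions: LiN(i-Pr)2 (2.2 equiv), THF, −78 to 0 °C; then 16, −78 to 0 °C; aq HCl
Reagents that add atoms: none
Why: γ-Acylation of a β-keto ester dianion by a Weinreb amide, whose chelated tetrahedral intermediate prevents over-addition; the new C4 stereocentre forms without control as a racemate and becomes sp2 in the next step.

Step 12
Reactants: 17 methyl 4-methyl-3,5-dioxoheptanoate
Product: 18 6-ethyl-4-hydroxy-5-methyl-2H-pyran-2-one
Conditions: DBU (1.5 equiv), toluene, 110 °C; then aq HCl
Reagents that add atoms: none
Why: Base-mediated lactonisation of a 3,5-dioxo ester: the enol oxygen of the C5 ketone attacks the ester, methanol is lost, and the product tautomerises to the 4-hydroxy-2-pyranone.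

Step 13
Reactants: 14 1-(5,7-dihydroxy-2,2-dimethyl-2H-chromen-6-yl)-2-methylpropan-1-one; 18 6-ethyl-4-hydroxy-5-methyl-2H-pyran-2-one
Product: 21 3-{[5,7-dihydroxy-2,2-dimethyl-6-(2-methylpropanoyl)-2H-chromen-8-yl]methyl}-6-ethyl-4-hydroxy-5-methyl-2H-pyran-2-one, via pyranone Mannich base 19 (not isolated), via 3-methylidenepyran-2,4-dione 20 (not isolated)
Conditions: 18, CH2=N(CH3)2+ I− (1.0 equiv), MeCN, room temperature; then 14 (1.0 equiv), 60 °C
Reagents that add atoms: N,N-dimethylmethaniminium iodide (Eschenmoser's salt), C=[N+](C)C.[I-]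
Why: Mannich aminomethylation of the pyranone at C3, thermal loss of dimethylamine to the 3-methylidene-2,4-dione (a quinone-methide-like acceptor) and Friedel–Crafts-type conjugate addition by C8, the only unsubstituted carbon of the acylphloroglucinol ring, should give the methylene-bridged product.

**Compound list**

1 | phloroglucinol (benzene-1,3,5-triol) | Oc1cc(O)cc(O)c1 | starting material
2 | 2-methylpropanoyl chloride | CC(C)C(Cl)=O | starting material
3 | 2-methyl-1-(2,4,6-trihydroxyphenyl)propan-1-one | CC(C)C(=O)c1c(O)cc(O)cc1O | intermediate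
4 | 1-{2,6-dihydroxy-4-[tri(propan-2-yl)silyloxy]phenyl}-2-methylpropan-1-one | CC(C)C(=O)c1c(O)cc(O[Si](C(C)C)(C(C)C)C(C)C)cc1O | intermediate
5 | 1-{2,6-dihydroxy-3-iodo-4-[tri(propan-2-yl)silyloxy]phenyl}-2-methylpropan-1-one | CC(C)C(=O)c1c(O)cc(O[Si](C(C)C)(C(C)C)C(C)C)c(I)c1O | intermediate
6 | 1-{3-iodo-2,6-bis(methoxymethoxy)-4-[tri(propan-2-yl)silyloxy]phenyl}-2-methylpropan-1-one | CC(C)C(=O)c1c(OCOC)cc(O[Si](C(C)C)(C(C)C)C(C)C)c(I)c1OCOC | intermediate
7 | 2-ethenyl-4,4,5,5-tetramethyl-1,3,2-dioxaborolane | C=CB1OC(C)(C)C(C)(C)O1 | starting material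
8 | 1-{3-ethenyl-2,6-bis(methoxymethoxy)-4-[tri(propan-2-yl)silyloxy]phenyl}-2-methylpropan-1-one | CC(C)C(=O)c1c(OCOC)cc(O[Si](C(C)C)(C(C)C)C(C)C)c(C=C)c1OCOC | intermediate
9 | 1-[3-ethenyl-4-hydroxy-2,6-bis(methoxymethoxy)phenyl]-2-methylpropan-1-one | CC(C)C(=O)c1c(OCOC)cc(O)c(C=C)c1OCOC | intermediate
10 | 2-methylbut-3-en-2-ol | CC(C)(O)C=C | starting material
11 | tert-butyl 2-methylbut-3-en-2-yl carbonate | CC(C)(C)OC(=O)OC(C)(C)C=C | intermediate
12 | 1-[3-ethenyl-2,6-bis(methoxymethoxy)-4-(2-methylbut-3-en-2-yloxy)phenyl]-2-methylpropan-1-one | CC(C)C(=O)c1c(OCOC)cc(OC(C)(C)C=C)c(C=C)c1OCOC | intermediate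
13 | 1-[5,7-bis(methoxymethoxy)-2,2-dimethyl-2H-chromen-6-yl]-2-methylpropan-1-one | CC(C)C(=O)c1c(OCOC)cc2OC(C)(C)C=Cc2c1OCOC | intermediate
14 | 1-(5,7-dihydroxy-2,2-dimethyl-2H-chromen-6-yl)-2-methylpropan-1-one | CC(C)C(=O)c1c(O)cc2OC(C)(C)C=Cc2c1O | intermediate
15 | methyl 3-oxopentanoate | CCC(=O)CC(=O)OC | starting material
16 | N-methoxy-N-methylpropanamide | CCC(=O)N(C)OC | starting material
17 | methyl 4-methyl-3,5-dioxoheptanoate (racemic) | CCC(=O)C(C)C(=O)CC(=O)OC | intermediate
18 | 6-ethyl-4-hydroxy-5-methyl-2H-pyran-2-one | CCc1oc(=O)cc(O)c1C | intermediate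
19 | 3-[(dimethylamino)methyl]-6-ethyl-4-hydroxy-5-methyl-2H-pyran-2-one | CCc1oc(=O)c(CN(C)C)c(O)c1C | intermediate
20 | 6-ethyl-5-methyl-3-methylidene-2H-pyran-2,4(3H)-dione | CCC1=C(C)C(=O)C(=C)C(=O)O1 | intermediate
21 | 3-{[5,7-dihydroxy-2,2-dimethyl-6-(2-methylpropanoyl)-2H-chromen-8-yl]methyl}-6-ethyl-4-hydroxy-5-methyl-2H-pyran-2-one | CCc1oc(=O)c(Cc2c(O)c(C(=O)C(C)C)c(O)c3c2OC(C)(C)C=C3)c(O)c1C | target

**Step count and risks**

Total step count: 13. Longest linear sequence: 10 steps (steps 1 to 6, 8, 9, 10 and 13); step 7 and steps 11 and 12 are side branches.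

Steps most likely to fail:

Step 8. The ortho-substituted phenoxide may attack the less hindered terminus of the allyl palladium cation, or the branched ether may re-ionise and drift to the linear prenyl ether. The fallback avoids palladium allyl chemistry. It sets out from 9, which would be O-alkylated with 3-chloro-3-methylbut-1-yne (CuCl2 as catalyst, DBU, MeCN, 0 °C) to give 1-[3-ethenyl-2,6-bis(methoxymethoxy)-4-(2-methylbut-3-yn-2-yloxy)phenyl]-2-methylpropan-1-one F1. Semi-hydrogenation of the terminal alkyne (H2, Pd/CaCO3 poisoned with Pb(OAc)2, quinoline, EtOAc, room temperature, stopped after one equivalent of hydrogen) would then give the tertiary allyl ether, and the fallback comes back to the route at 12.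

Step 9. Ring closure at the twisted, di-ortho-substituted styrene and the neopentyl-type alkene may be slow enough that intermolecular cross-metathesis, alkene migration by ruthenium hydrides or thermal [3,3] shift of the allyl ether takes over. The fallback forms the pyran ring by a pericyclic cascade instead of metathesis. It sets out from 3, which would be alkylated at the non-chelated para hydroxyl with 3-chloro-3-methylbut-1-yne (CuCl2 as catalyst, DBU, MeCN, 0 °C) to give 1-[2,6-dihydroxy-4-(2-methylbut-3-yn-2-yloxy)phenyl]-2-methylpropan-1-one F2. Heating F2 in N,N-diethylaniline at about 150 °C should bring about propargyl Claisen rearrangement, hydrogen shift and oxa-6π electrocyclisation. Closure is expected through the oxygen that carried the propargyl group, since the neighbouring hydroxyl is tied up in a hydrogen bond to the ketone. The fallback comes back to the route at 14.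

Step 13. The methylidene-dione may be captured by a second pyranone, or the aminomethylation may be shared between the two partners, so that symmetrical methylene-bridged dimers form in place of the mixed product. The fallback reverses the roles of the partners and isolates the electrophile precursor. It sets out from 14, which would undergo a phenolic Mannich reaction at C8 (aqueous CH2O, Me2NH, EtOH, room temperature) to give 1-{8-[(dimethylamino)methyl]-5,7-dihydroxy-2,2-dimethyl-2H-chromen-6-yl}-2-methylpropan-1-one F3. Heating purified F3 with 18 in dioxane at 100 °C should expel dimethylamine to an ortho-quinone methide, which C3 of the pyranone traps, and the fallback comes back to the route at 21.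

**Further compounds**

F1 | step 8 | 1-[3-ethenyl-2,6-bis(methoxymethoxy)-4-(2-methylbut-3-yn-2-yloxy)phenyl]-2-methylpropan-1-one | CC(C)C(=O)c1c(OCOC)cc(OC(C)(C)C#C)c(C=C)c1OCOC
F2 | step 9 | 1-[2,6-dihydroxy-4-(2-methylbut-3-yn-2-yloxy)phenyl]-2-methylpropan-1-one | CC(C)C(=O)c1c(O)cc(OC(C)(C)C#C)cc1O
F3 | step 13 | 1-{8-[(dimethylamino)methyl]-5,7-dihydroxy-2,2-dimethyl-2H-chromen-6-yl}-2-methylpropan-1-one | CC(C)C(=O)c1c(O)c(CN(C)C)c2OC(C)(C)C=Cc2c1O
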